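**Retrosynthetic overview**
C1–C8 and C10 of the bicycle, with methyl carbons C17–C20, are the thirteen carbons of (R)-α-ionone (its stereocentre becomes C5), so ring B lacks only C9.
Key disconnection C8–C9: palladium-catalysed intramolecular α-alkenylation of a C9 ester enolate with the C8 (Z)-enol triflate; ring A is the ionone ring and ring B closes last.
C9 and C11 come from triethyl orthoacetate by a Johnson–Claisen rearrangement that builds quaternary C10 trans to the C5 side chain.
Ring A passes through the ring closure as a non-enolisable 2-ethoxy-1-en-3-one, because C3 cannot be set reliably on the monocycle and C1=C2 could not be told from C7=C8 afterwards; C3 is then set by hydride reduction of the rigid trans-decalin and the C2 ketone is released last by enol ether hydrolysis.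
Side chain C12–C16: propargylation of the C11 iodide, zirconium-catalysed carboalumination with formaldehyde capture, acetylation.

Key step: step 12

Remark: labdane numbering (C1–C20) is used for the target and every intermediate, and (R)-α-ionone of high enantiomeric purity is taken to be purchasable.

Step 1
Reactants: 1 (R)-α-ionone; 2 ethylene glycol
Product: 3 (R)-α-ionone ethylene ketal
Conditions: HC(OEt)3, p-TsOH (cat.), rt
Reagents that add atoms: ethylene glycol, OCCO
Why: Acid-catalysed dioxolane formation with the orthoformate as water scavenger masks the methyl ketone at room temperature and should leave the C6=C7 and C1=C10 olefins and the C5 stereocentre in place.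

Step 2
Reactants: 3 (R)-α-ionone ethylene ketal; 4 tert-butyl hydroperoxide
Product: 5 C2 enone ketal
Conditions: t-BuOOH, dirhodium tetrakis(caprolactamate) Rh2(cap)4 (1 mol %), K2CO3, CH2Cl2, rt
Reagents that add atoms: tert-butyl hydroperoxide, CC(C)(C)OO
Why: Radical allylic oxidation (tert-butylperoxy chain under dirhodium catalysis) should attack C2, the only allylic methylene, and give the enone conjugated with C1=C10, while the tertiary, doubly allylic C5–H between two fully substituted carbons is shielded.

Step 3
Reactants: 5 C2 enone ketal; 6 tert-butyldimethylsilyl chloride; 7 3-chloroperbenzoic acid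
Product: 9 C3-silyloxy enone ketal, via silyl dienol ether 8 (not isolated)
Conditions: LiN(i-Pr)2, THF, −78 °C (ketone added to base); t-BuMe2SiCl, HMPA, −78 → 0 °C; pentane work-up; then m-CPBA, NaHCO3, CH2Cl2, −20 → 0 °C
Reagents that add atoms: tert-butyldimethylsilyl chloride, CC(C)(C)[Si](C)(C)Cl; 3-chloroperbenzoic acid, OOC(=O)c1cccc(Cl)c1
Why: Rubottom oxidation: kinetic deprotonation at C3 (the α' position) gives the cross-conjugated silyl dienol ether, the peracid epoxidises its C2=C3 bond on the face away from the pseudo-axial C5 side chain and silicon shifts to the new oxygen, so the C3 silyloxy group should end trans to the side chain (a temporary centre, erased in step 7).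

Step 4
Reactants: 9 C3-silyloxy enone ketal
Product: 10 C2 allylic alcohol
Conditions: Li[HB(s-Bu)3] (L-Selectride), THF, −78 °C; aq. NH4Cl at −78 °C
Reagents that add atoms: none
Why: 1,2-Reduction of the β,β-disubstituted enone by the bulky trialkylborohydride should occur by equatorial attack on the face opposite both the pseudo-axial C4 methyl and the C3 silyloxy group, setting the C2 carbinol with its oxygen pseudo-axial, cis to C3–O and trans to the C5 side chain (cold quench limits silyl migration).

Step 5
Reactants: 10 C2 allylic alcohol; 11 triethyl orthoacetate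
Product: 13 Claisen ester with quaternary C10, via ketene acetal 12 (not isolated)
Conditions: MeC(OEt)3 (excess), EtCO2H (cat.), xylene, 140 °C, EtOH distilled off
Reagents that add atoms: triethyl orthoacetate, CC(OCC)(OCC)OCC
Why: Johnson–Claisen rearrangement: orthoester exchange and loss of ethanol give ketene acetal 12, whose suprafacial [3,3] shift transfers the C2 configuration to C10, so the quaternary stereocentre C10 is set with CH2CO2Et (C9, C11) trans to the C5 side chain and the olefin moves to C1=C2.

Step 6
Reactants: 13 Claisen ester with quaternary C10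
Product: 14 C3 allylic alcohol
Conditions: Bu4NF, THF, rt
Reagents that add atoms: none
Why: Fluoride-induced cleavage of the silyl ether frees the allylic C3 alcohol without touching the ethyl ester or the ketal.

Step 7
Reactants: 14 C3 allylic alcohol
Product: 15 ring A enone (C1=C2–C3=O)
Conditions: Dess–Martin periodinane, NaHCO3, CH2Cl2, rt
Reagents that add atoms: none
Why: Dess–Martin oxidation of the allylic alcohol gives an enone that has no enolisable hydrogen (C4 and C10 are quaternary) and in which the provisional C3 centre is erased.

Step 8
Reactants: 15 ring A enone (C1=C2–C3=O); 4 tert-butyl hydroperoxide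
Product: 16 1,2-epoxy-3-ketone
Conditions: t-BuOOH (anhydrous), DBU, CH2Cl2, 0 °C → rt
Reagents that add atoms: tert-butyl hydroperoxide, CC(C)(C)OO
Why: Weitz–Scheffer (nucleophilic) epoxidation: the hydroperoxide anion adds only to the electron-poor ring enone at C1 and closes the epoxide, the isolated C6=C7 olefin being inert to a nucleophilic oxidant, and the epoxide configuration is of no consequence because C1 and C2 become sp2 again in step 9.

Step 9
Reactants: 16 1,2-epoxy-3-ketone; 17 sodium ethoxide
Product: 18 2-ethoxy-1-en-3-one ketal
Conditions: NaOEt, EtOH, reflux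
Reagents that add atoms: sodium ethoxide, CC[O-].[Na+]
Why: Base-mediated conversion of an α,β-epoxy ketone into an α-alkoxy enone: ethoxide opens the epoxide at C2 (activated by the carbonyl, whereas C1 is neopentyl) and E1cB loss of the C1 hydroxyl gives the diosphenol ethyl ether, a Favorskii pathway being excluded by quaternary C4 and transesterification being degenerate with ethoxide.

Step 10
Reactants: 18 2-ethoxy-1-en-3-one ketal; 19 water
Product: 20 2-ethoxy-enone with (E)-enone side chain
Conditions: (CO2H)2, THF–H2O, rt
Reagents that add atoms: water, O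
Why: Mild acid hydrolysis cleaves the allylic dioxolane through its stabilised oxocarbenium ion, whereas the ring A enol ether is deactivated by conjugation with the C3 carbonyl and should survive.

Step 11
Reactants: 20 2-ethoxy-enone with (E)-enone side chain; 21 triethylsilane; 22 N-phenylbis(trifluoromethanesulfonimide)
Product: 24 ring A ester with (Z)-enol triflate side chain, via triethylsilyl enol ether 23 (not isolated)
Conditions: Et3SiH (1.05 equiv), RhCl(PPh3)3 (1 mol %), benzene, 50 °C; concentrate; CsF, PhNTf2, DME, rt
Reagents that add atoms: N-phenylbis(trifluoromethanesulfonimide), FC(F)(F)S(=O)(=O)N(c1ccccc1)S(=O)(=O)C(F)(F)F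
Why: Conjugate (1,4-) hydrosilylation of the acyclic enone through its s-cis conformer delivers hydride to C6 and silicon to oxygen, giving the C7=C8 silyl enol ether regiospecifically and with Z geometry (C6 cis to oxygen), and fluoride then releases the enolate for O-sulfonylation with retention of position and geometry; the ring A enone is α-alkoxy-substituted, neopentyl at its β-carbon and locked s-trans, and should react more slowly.

Step 12
Reactants: 24 ring A ester with (Z)-enol triflate side chain
Product: 26 bicyclic C11 ethyl ester, via lithium dienolate 25 (not isolated)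
Conditions: LiN(SiMe3)2 (2.2 equiv), Pd2(dba)3 (2.5 mol %), P(t-Bu)3 (10 mol %), toluene (0.01 M), rt → 50 °C; then AcOH, THF, −78 °C
Reagents that add atoms: none
Why: Zerovalent palladium, formed from Pd2(dba)3 and P(t-Bu)3, inserts into the C8–O bond of the enol triflate, the lithium ester enolate displaces triflate on palladium and binds through C9 to give a seven-membered palladacycle, and reductive elimination forms the C8–C9 bond, after which the second equivalent of base converts the more acidic β,γ-unsaturated product ester into dienolate 25. The closest known reaction type is the palladium-catalysed α-alkenylation of enolates with alkenyl halides and triflates, known between separate partners for ester enolates and within one molecule for ketone and ester enolates. Ring B is closed as a six-membered ring by C–C reductive elimination from the palladacycle, with the C7=C8 double bond left inside the new ring, and the trans ring fusion follows from the trans C5 and C10 arms fixed in step 5. The one new stereocentre, C9, is not set in the bond-forming event but by kinetic α-protonation of dienolate 25 with acetic acid at −78 °C on the face opposite the axial C20 methyl, which places C11 equatorial and H9 cis to H5. The step needs the Z enol triflate, since only with C6 cis to the leaving group can C8 reach C9, and this is secured by the s-cis hydrosilylation of step 11; it needs a single enolisable site, secured by the ring A ethoxy-enone, which has no α or γ hydrogen; and it needs a palladium enolate that cannot undergo β-hydride elimination, secured because C10 is quaternary.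

Step 13
Reactants: 26 bicyclic C11 ethyl ester
Product: 27 C3,C11-diol with ring A enol ether
Conditions: LiAlH4, THF, −78 → 0 °C; H2O then NaOH (aq.) work-up
Reagents that add atoms: none
Why: Hydride reduction of the ester to the C11 alcohol and 1,2-reduction of the enone in one operation; in the rigid trans-decalin the small hydride should attack C3 axially, on the face opposite the axial C4 methyl and C20, which sets the C3 stereocentre as the equatorial alcohol (cis to C20), while the enol ether is inert.

Step 14
Reactants: 27 C3,C11-diol with ring A enol ether; 28 iodine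
Product: 29 C11 iodide
Conditions: PPh3, I2, imidazole (premixed), CH2Cl2, 0 °C
Reagents that add atoms: iodine, II
Why: Appel-type iodination through the alkoxyphosphonium salt is selective for the primary C11 alcohol over the secondary C3 alcohol next to the gem-dimethyl carbon, and premixing PPh3 with iodine keeps free iodine away from the enol ether.

Step 15
Reactants: 29 C11 iodide; 30 1-(trimethylsilyl)propyne
Product: 32 terminal alkyne, via silylated alkyne 31 (not isolated)
Conditions: n-BuLi, THF, −78 °C (2.5 equiv of lithio reagent); 29, HMPA, −78 → 0 °C; then K2CO3, MeOH, rt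
Reagents that add atoms: 1-(trimethylsilyl)propyne, CC#C[Si](C)(C)C
Why: SN2 alkylation of the propargylic lithium reagent from 1-(trimethylsilyl)propyne (silicon blocks the acetylenic terminus; one extra equivalent is consumed by the C3 hydroxyl) adds C12–C14, and methanolysis of the C–Si bond then gives the terminal alkyne.

Step 16
Reactants: 32 terminal alkyne; 33 trimethylaluminium; 34 formaldehyde (as paraformaldehyde)
Product: 36 13E allylic diol, via alkenylalane 35 (not isolated)
Conditions: AlMe3 (4 equiv), Cp2ZrCl2 (0.5 equiv), CH2Cl2, 0 °C → rt; volatiles removed; n-BuLi, THF–hexane, −78 °C; (CH2O)n, −78 °C → rt; aq. NaOH work-up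
Reagents that add atoms: trimethylaluminium, C[Al](C)C; formaldehyde, C=O
Why: Negishi zirconium-catalysed carboalumination adds methyl and aluminium syn across the terminal alkyne with methyl at C13, and the derived alanate captures formaldehyde with retention, so the 13E trisubstituted olefin and C15 arise in one operation (the C3 hydroxyl is carried as its aluminium alkoxide).

Step 17
Reactants: 36 13E allylic diol; 37 acetic anhydride
Product: 38 C15 acetate with ring A enol ether
Conditions: Ac2O (1.1 equiv), pyridine, CH2Cl2, 0 °C
Reagents that add atoms: acetic anhydride, CC(=O)OC(C)=O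
Why: Acylation under mild conditions should be selective for the primary allylic C15 alcohol over the secondary C3 alcohol, which is hindered by the C4 gem-dimethyl group.

Step 18
Reactants: 38 C15 acetate with ring A enol ether; 19 water
Product: 39 CNP0164008.1 (target)
Conditions: (CO2H)2, THF–H2O, rt
Reagents that add atoms: water, O
Why: Mild acid hydrolysis of the enol ether (protonation at C1, hydration of the C2 oxocarbenium ion, loss of ethanol) unmasks the C2 ketone next to the free C3 alcohol under conditions that should neither enolise the ketol nor cleave the allylic acetate.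

**Compound list**
1 | (R)-α-ionone | CC(=O)/C=C/[C@H]1C(C)=CCCC1(C)C | starting material
2 | ethylene glycol | OCCO | starting material
3 | (R)-α-ionone ethylene ketal (2-methyl-2-[(E)-2-[(1R)-2,6,6-trimethylcyclohex-2-en-1-yl]ethenyl]-1,3-dioxolane) | CC1(/C=C/[C@H]2C(C)=CCCC2(C)C)OCCO1 | intermediate
4 | tert-butyl hydroperoxide | CC(C)(C)OO | starting material
5 | C2 enone ketal (ring ketone at C2 conjugated with C1=C10; C5 as in 1) | CC1(/C=C/[C@H]2C(C)=CC(=O)CC2(C)C)OCCO1 | intermediate
6 | tert-butyldimethylsilyl chloride | CC(C)(C)[Si](C)(C)Cl | starting material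
7 | 3-chloroperbenzoic acid | OOC(=O)c1cccc(Cl)c1 | starting material
8 | cross-conjugated silyl dienol ether (C10=C1–C2(OSi)=C3) | CC1(/C=C/[C@H]2C(C)=CC(O[Si](C)(C)C(C)(C)C)=CC2(C)C)OCCO1 | intermediate
9 | C3-silyloxy enone ketal (C3–OSi trans to the C5 side chain) | CC1(/C=C/[C@H]2C(C)=CC(=O)[C@H](O[Si](C)(C)C(C)(C)C)C2(C)C)OCCO1 | intermediate
10 | C2 allylic alcohol (C2–OH cis to C3–OSi and trans to the C5 side chain) | CC1(/C=C/[C@H]2C(C)=C[C@H](O)[C@H](O[Si](C)(C)C(C)(C)C)C2(C)C)OCCO1 | intermediate
11 | triethyl orthoacetate | CC(OCC)(OCC)OCC | starting material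
12 | mixed ketene acetal on the C2 oxygen of 10 | CC1(/C=C/[C@H]2C(C)=C[C@H](OC(=C)OCC)[C@H](O[Si](C)(C)C(C)(C)C)C2(C)C)OCCO1 | intermediate
13 | Claisen ester (quaternary C10 with CH2CO2Et trans to the C5 side chain; C1=C2; C3–OSi) | CCOC(=O)C[C@]1(C)C=C[C@H](O[Si](C)(C)C(C)(C)C)C(C)(C)[C@H]1/C=C/C2(C)OCCO2 | intermediate
14 | C3 allylic alcohol | CCOC(=O)C[C@]1(C)C=C[C@H](O)C(C)(C)[C@H]1/C=C/C2(C)OCCO2 | intermediate
15 | ring A enone (C1=C2–C3=O) | CCOC(=O)C[C@]1(C)C=CC(=O)C(C)(C)[C@H]1/C=C/C2(C)OCCO2 | intermediate
16 | 1,2-epoxy-3-ketone (epoxide drawn on the face opposite the C5 side chain; either epoxide serves) | CCOC(=O)C[C@]1(C)[C@@H]2O[C@@H]2C(=O)C(C)(C)[C@H]1/C=C/C3(C)OCCO3 | intermediate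
17 | sodium ethoxide, NaOEt | CC[O-].[Na+] | starting material
18 | 2-ethoxy-1-en-3-one ketal (diosphenol ethyl ether) | CCOC(=O)C[C@]1(C)C=C(OCC)C(=O)C(C)(C)[C@H]1/C=C/C2(C)OCCO2 | intermediate
19 | water | O | starting material
20 | 2-ethoxy-1-en-3-one with (E)-C6=C7–C8=O side chain | CCOC(=O)C[C@]1(C)C=C(OCC)C(=O)C(C)(C)[C@H]1/C=C/C(C)=O | intermediate
21 | triethylsilane | CC[SiH](CC)CC | starting material
22 | N-phenylbis(trifluoromethanesulfonimide) | FC(F)(F)S(=O)(=O)N(c1ccccc1)S(=O)(=O)C(F)(F)F | starting material
23 | (Z)-C7=C8 triethylsilyl enol ether | CCOC(=O)C[C@]1(C)C=C(OCC)C(=O)C(C)(C)[C@H]1C/C=C(/C)O[Si](CC)(CC)CC | intermediate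
24 | ring A ester with (Z)-enol triflate side chain (key-step precursor) | CCOC(=O)C[C@]1(C)C=C(OCC)C(=O)C(C)(C)[C@H]1C/C=C(/C)OS(=O)(=O)C(F)(F)F | intermediate
25 | lithium dienolate of 26 | CCOC([O-])=C1C(C)=CC[C@@H]2C(C)(C)C(=O)C(OCC)=C[C@@]12C.[Li+] | intermediate
26 | bicyclic C11 ethyl ester (trans-decalin; 2-ethoxy-1,7-dien-3-one; H9 cis to H5, both trans to C20) | CCOC(=O)[C@@H]1C(C)=CC[C@@H]2C(C)(C)C(=O)C(OCC)=C[C@@]12C | intermediate
27 | diol (C11–OH; equatorial C3–OH cis to C20; 2-ethoxy-Δ1 enol ether) | OC[C@@H]1C(C)=CC[C@@H]2C(C)(C)[C@H](O)C(OCC)=C[C@@]12C | intermediate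
28 | iodine | II | starting material
29 | C11 iodide | IC[C@@H]1C(C)=CC[C@@H]2C(C)(C)[C@H](O)C(OCC)=C[C@@]12C | intermediate
30 | 1-(trimethylsilyl)propyne | CC#C[Si](C)(C)C | starting material
31 | C14-silylated alkyne | C[Si](C)(C)C#CCC[C@@H]1C(C)=CC[C@@H]2C(C)(C)[C@H](O)C(OCC)=C[C@@]12C | intermediate
32 | terminal alkyne (C13≡C14) | C#CCC[C@@H]1C(C)=CC[C@@H]2C(C)(C)[C@H](O)C(OCC)=C[C@@]12C | intermediate
33 | trimethylaluminium, AlMe3 | C[Al](C)C | starting material
34 | formaldehyde (used as paraformaldehyde) | C=O | starting material
35 | (E)-alkenyl dimethylalane (C3 oxygen as dimethylaluminium alkoxide) | C[Al](C)/C=C(\C)CC[C@@H]1C(C)=CC[C@@H]2C(C)(C)[C@H](O[Al](C)C)C(OCC)=C[C@@]12C | intermediate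
36 | 13E allylic diol (C15–OH and C3–OH) | OC/C=C(\C)CC[C@@H]1C(C)=CC[C@@H]2C(C)(C)[C@H](O)C(OCC)=C[C@@]12C | intermediate
37 | acetic anhydride | CC(=O)OC(C)=O | starting material
38 | C15 acetate with ring A enol ether | CC(=O)OC/C=C(\C)CC[C@@H]1C(C)=CC[C@@H]2C(C)(C)[C@H](O)C(OCC)=C[C@@]12C | intermediate
39 | CNP0164008.1, 3-hydroxy-2-oxolabda-7,13E-dien-15-yl acetate | CC(=O)OC/C=C(\C)CC[C@@H]1C(C)=CC[C@@H]2C(C)(C)[C@H](O)C(=O)C[C@@]12C | target

**Total step count:** 18. **Longest linear sequence:** 18 steps, from 1.

**Steps most likely to fail**

Step 12. The alkenylpalladium intermediate may be diverted before the enolate reaches it (Heck-type insertion into the ring A enone from the conformer with an axial side chain), the base may eliminate triflate to an alkyne, or the enolate may self-condense. The fallback takes the strong base out of the coupling; it sets out from 24 and returns at 26. The ester is enolised once at −78 °C and trapped (LiN(SiMe3)2, Me3SiCl, THF) as the silyl ketene acetal F1. N-Bromosuccinimide converts this into the α-bromo ester F2. Zinc insertion (activated Zn, THF) gives the Reformatsky reagent, which is coupled with the enol triflate in the same molecule by a Negishi-type reaction (Pd(dba)2, P(t-Bu)3, THF, rt), giving 26. Should C9 form unselectively, one passage through dienolate 25 with cold acetic acid, as in step 12, would correct it.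

Step 11. Chemoselectivity may be lost by hydride delivery to the ring A enone as well, and in the fluoride stage the freed enolate may add to the ring A enone or scramble its position and geometry before O-sulfonylation. The fallback sets out from 20 and returns at 24. Catecholborane (THF, rt) reduces only enones that can reach the s-cis conformer, so after aqueous work-up the saturated methyl ketone F3 should result with the ring A enone intact. Equilibrating silylation (Me3SiCl, NaI, Et3N, MeCN) should give mainly the more substituted (Z)-trimethylsilyl enol ether F4, which CsF and PhNTf2 (DME, rt) convert into 24.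

Step 15. Elimination may take the place of substitution: the basic propargyl anion can remove the allylic C9 hydrogen of the β-branched iodide. The fallback reverses the polarity; it sets out from 29 and returns at 31. NaO2SPh (DMF, 60 °C), a soft and non-basic nucleophile, gives the C11 phenyl sulfone F5. Its dianion (n-BuLi, 2.2 equiv, THF, −78 °C) is alkylated at C11 by the unhindered 3-bromo-1-(trimethylsilyl)propyne to give the propargylated sulfone F6. Reductive desulfonylation (Na(Hg), Na2HPO4, MeOH, −20 °C) gives 31, which is desilylated to 32 as in step 15.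

**Further compounds**
F1 | step 12 | silyl ketene acetal of ester 24 | CCOC(O[Si](C)(C)C)=C[C@]1(C)C=C(OCC)C(=O)C(C)(C)[C@H]1C/C=C(/C)OS(=O)(=O)C(F)(F)F
F2 | step 12 | α-bromo ester (C9 bromide, either epimer) | CCOC(=O)C(Br)[C@]1(C)C=C(OCC)C(=O)C(C)(C)[C@H]1C/C=C(/C)OS(=O)(=O)C(F)(F)F
F3 | step 11 | saturated methyl ketone | CCOC(=O)C[C@]1(C)C=C(OCC)C(=O)C(C)(C)[C@H]1CCC(C)=O
F4 | step 11 | (Z)-trimethylsilyl enol ether | CCOC(=O)C[C@]1(C)C=C(OCC)C(=O)C(C)(C)[C@H]1C/C=C(/C)O[Si](C)(C)C
F5 | step 15 | C11 phenyl sulfone | O=S(=O)(C[C@@H]1C(C)=CC[C@@H]2C(C)(C)[C@H](O)C(OCC)=C[C@@]12C)c1ccccc1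
F6 | step 15 | propargylated sulfone (C11 either epimer) | C[Si](C)(C)C#CCC([C@@H]1C(C)=CC[C@@H]2C(C)(C)[C@H](O)C(OCC)=C[C@@]12C)S(=O)(=O)c1ccccc1
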